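**Retrosynthetic overview**
1. The target lactone (ring B, C9–O–C9′) comes from a seco dihydroxy acid. That acid comes from hydride opening of an isomeric lactone acid (ring A, C7–O–C9′=O), so the C7–O bond and all three stereocentres are carried over unchanged.
2. Ring A comes from a p-quinone methide at C7 captured by the C9′ carboxyl of a (2R,3R)-dibenzylsuccinic acid, the same closure that builds the furofuran and dilactone lignans. The single free phenol decides which benzylic carbon is oxidised, which carboxyl closes, and therefore which carbonyl is later reduced.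
3. The diacid comes from an 8–8′ one-electron coupling of two C6C3 enolates. Each is steered by a valine-derived oxazolidinone, which plays the part of the dirigent protein.
4. Ring order: ring A forms first (step 5). Ring B forms second (step 6), as ring A is opened.

Assumption: lignan numbering is used (C7–C9 is the side chain of the guaiacyl unit, C7′–C9′ that of the veratryl unit). The SMILES is read as (3S,4R)-4-(3,4-dimethoxybenzyl)-3-[(S)-hydroxy(4-hydroxy-3-methoxyphenyl)methyl]oxolan-2-one, a trans lactone with 7S,8S,8′R.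

**Step 1**
Reactants: 1 3-(3,4-dimethoxyphenyl)propanoic acid; 2 (4S)-4-isopropyl-1,3-oxazolidin-2-one
Product: 4 (4S)-3-[3-(3,4-dimethoxyphenyl)propanoyl]-4-isopropyl-1,3-oxazolidin-2-one, via mixed pivalic anhydride 3 (not isolated)
Conditions: PivCl (1.05 equiv), Et3N (2.5 equiv), THF, −20 °C; then LiCl, 2, −20 °C → rt
Reagents that add atoms: none
Why: Mixed-anhydride N-acylation of an oxazolidinone under LiCl/Et3N conditions, in which nitrogen attacks the unhindered arylpropanoyl carbonyl of 3 rather than the tert-butyl-shielded one, no stereocentre is created and C4 of the auxiliary is untouched.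

**Step 2**
Reactants: 5 3-(4-hydroxy-3-methoxyphenyl)propanoic acid (dihydroferulic acid); 2 (4S)-4-isopropyl-1,3-oxazolidin-2-one
Product: 7 (4S)-4-isopropyl-3-[3-(3-methoxy-4-pivaloyloxyphenyl)propanoyl]-1,3-oxazolidin-2-one, via O-pivaloyl mixed anhydride 6 (not isolated)
Conditions: PivCl (2.2 equiv), Et3N (4.5 equiv), THF, 0 °C; then LiCl, 2, rt
Reagents that add atoms: pivaloyl chloride, CC(C)(C)C(=O)Cl
Why: The same mixed-anhydride N-acylation, in which the second equivalent of PivCl O-acylates the phenol in the same flask, so the oxidisable phenol is masked for step 3 without a separate protection step and no stereocentre is created.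

**Step 3**
Reactants: 4 (4S)-3-[3-(3,4-dimethoxyphenyl)propanoyl]-4-isopropyl-1,3-oxazolidin-2-one; 7 (4S)-4-isopropyl-3-[3-(3-methoxy-4-pivaloyloxyphenyl)propanoyl]-1,3-oxazolidin-2-one
Product: 10 (2R,3R)-2-(3,4-dimethoxybenzyl)-3-(3-methoxy-4-pivaloyloxybenzyl)-1,4-bis[(4S)-4-isopropyl-2-oxo-1,3-oxazolidin-3-yl]butane-1,4-dione, via veratryl imide lithium Z-enolate 8 (not isolated), via guaiacyl imide lithium Z-enolate 9 (not isolated)
Conditions: 4 (3 equiv) + 7 (1 equiv), LiN(iPr)2 (4.2 equiv), THF, −78 °C; CuCl2 (4.4 equiv), DMF, −78 → 0 °C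
Reagents that add atoms: none
Why: Oxidative enolate coupling, the laboratory counterpart of the 8–8′ radical coupling of two phenylpropanoid units, in which CuCl2 (divalent copper, reduced to monovalent copper) takes one electron from each chelated Z-enolate and the C8–C8′ bond forms at each α-carbon on the face opposite the isopropyl group of its own (S)-auxiliary, giving R at C8 and R at C8′, while the threefold excess of cheap 4 steers about three quarters of 7 into the mixed dimer 10, which is separated on silica from both homodimers and from the minor diastereomers.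

**Step 4**
Reactants: 10 (2R,3R)-bis-imide
Product: 12 (2R,3R)-2-(3,4-dimethoxybenzyl)-3-(4-hydroxy-3-methoxybenzyl)butanedioic acid, via bis(peroxy acid) 11 (not isolated)
Conditions: LiOH (8 equiv), 30% H2O2 (20 equiv), THF/H2O 3:1, 0 °C → rt; aq Na2SO3; HCl to pH 2
Reagents that add atoms: hydrogen peroxide (delivered as LiOOH), OO
Why: Hydroperoxide cleavage of N-acyl oxazolidinones, in which LiOOH made in the flask attacks the exocyclic imide carbonyls and the aryl ester and Na2SO3 then reduces the peroxy acids, and because the reagent is nucleophilic but barely basic C8 and C8′ are not enolised and stay R,R while both auxiliaries (recovered) and the pivalate leave in one operation.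

**Step 5**
Reactants: 12 (2R,3R)-2-(3,4-dimethoxybenzyl)-3-(4-hydroxy-3-methoxybenzyl)butanedioic acid
Product: 14 (2S,3S,4R)-4-(3,4-dimethoxybenzyl)-2-(4-hydroxy-3-methoxyphenyl)-5-oxooxolane-3-carboxylic acid (ring A), via p-quinone methide 13 (not isolated)
Conditions: DDQ (1.05 equiv), dry 1,4-dioxane, no base, 15 °C → rt, 1 h; filter off the hydroquinone
Reagents that add atoms: none
Why: Dehydrogenation of a 4-alkylguaiacol to its p-quinone methide followed by intramolecular carboxyl capture (oxidative benzylic lactonisation, the closure that makes the ferulic acid dilactone and the furofuran lignans), in which only the free-phenol ring is oxidised so only C7 is activated, only the C9′ acid can reach C7 through a five-membered transition state (C9 would give a β-lactone), and in the A(1,3)-minimised rotamer of 13 (C8–H in the quinoid plane) C8′ and its carboxyl lie over one face, so oxygen adds there and places the aryl group trans to the C8 carboxyl (7S), which is also the thermodynamic isomer because the alternative is all-cis.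

**Step 6**
Reactants: 14 (2S,3S,4R)-lactone acid (ring A)
Product: 16 (3S,4R)-4-(3,4-dimethoxybenzyl)-3-[(S)-hydroxy(4-hydroxy-3-methoxyphenyl)methyl]oxolan-2-one (target; ring B), via seco dihydroxy acid 15 (not isolated)
Conditions: LiEt3BH (4.6 equiv), THF, −78 → −20 °C; AcOH/H2O, rt, 3 h
Reagents that add atoms: none
Why: Chemoselective hydride reduction of a lactone beside a lithium carboxylate followed by γ-lactonisation (reductive translactonisation), in which LiEt3BH first deprotonates CO2H and ArOH to hydride-inert salts and then reduces ring A at −78 °C far faster than the phenoxide can expel the carboxylate, no bond to C7, C8 or C8′ is broken so 7S,8S,8′R are kept, and on mild acidification only the primary 9′-OH can close a five-membered ring on C9, the same O9′-to-C9 closure that ends the secoisolariciresinol-to-matairesinol sequence.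

**Compound list**
1 | 3-(3,4-dimethoxyphenyl)propanoic acid | COc1ccc(CCC(=O)O)cc1OC | starting material
2 | (4S)-4-isopropyl-1,3-oxazolidin-2-one | CC(C)[C@H]1COC(=O)N1 | starting material
3 | 3-(3,4-dimethoxyphenyl)propanoic pivalic anhydride | COc1ccc(CCC(=O)OC(=O)C(C)(C)C)cc1OC | intermediate
4 | (4S)-3-[3-(3,4-dimethoxyphenyl)propanoyl]-4-isopropyl-1,3-oxazolidin-2-one | COc1ccc(CCC(=O)N2[C@@H](C(C)C)COC2=O)cc1OC | intermediate
5 | 3-(4-hydroxy-3-methoxyphenyl)propanoic acid | COc1cc(CCC(=O)O)ccc1O | starting material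
6 | 3-(3-methoxy-4-pivaloyloxyphenyl)propanoic pivalic anhydride | COc1cc(CCC(=O)OC(=O)C(C)(C)C)ccc1OC(=O)C(C)(C)C | intermediate
7 | (4S)-4-isopropyl-3-[3-(3-methoxy-4-pivaloyloxyphenyl)propanoyl]-1,3-oxazolidin-2-one | COc1cc(CCC(=O)N2[C@@H](C(C)C)COC2=O)ccc1OC(=O)C(C)(C)C | intermediate
8 | lithium (Z)-enolate of 4 | [Li+].[O-]/C(=C\Cc1ccc(OC)c(OC)c1)N1[C@@H](C(C)C)COC1=O | intermediate
9 | lithium (Z)-enolate of 7 | [Li+].[O-]/C(=C\Cc1ccc(OC(=O)C(C)(C)C)c(OC)c1)N1[C@@H](C(C)C)COC1=O | intermediate
10 | (2R,3R)-2-(3,4-dimethoxybenzyl)-3-(3-methoxy-4-pivaloyloxybenzyl)-1,4-bis[(4S)-4-isopropyl-2-oxo-1,3-oxazolidin-3-yl]butane-1,4-dione | O=C(N1[C@@H](C(C)C)COC1=O)[C@H](Cc1ccc(OC)c(OC)c1)[C@@H](Cc1ccc(OC(=O)C(C)(C)C)c(OC)c1)C(=O)N1[C@@H](C(C)C)COC1=O | intermediate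
11 | (2R,3R)-2-(3,4-dimethoxybenzyl)-3-(4-hydroxy-3-methoxybenzyl)butanediperoxoic acid | OOC(=O)[C@H](Cc1ccc(OC)c(OC)c1)[C@@H](Cc1ccc(O)c(OC)c1)C(=O)OO | intermediate
12 | (2R,3R)-2-(3,4-dimethoxybenzyl)-3-(4-hydroxy-3-methoxybenzyl)butanedioic acid | OC(=O)[C@H](Cc1ccc(OC)c(OC)c1)[C@@H](Cc1ccc(O)c(OC)c1)C(=O)O | intermediate
13 | (2R,3R)-2-(3,4-dimethoxybenzyl)-3-[(3-methoxy-4-oxocyclohexa-2,5-dien-1-ylidene)methyl]butanedioic acid | OC(=O)[C@H](Cc1ccc(OC)c(OC)c1)[C@@H](C=C1C=CC(=O)C(OC)=C1)C(=O)O | intermediate
14 | (2S,3S,4R)-4-(3,4-dimethoxybenzyl)-2-(4-hydroxy-3-methoxyphenyl)-5-oxooxolane-3-carboxylic acid | COc1cc([C@H]2OC(=O)[C@H](Cc3ccc(OC)c(OC)c3)[C@@H]2C(=O)O)ccc1O | intermediate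
15 | (2S,3R)-3-(3,4-dimethoxybenzyl)-4-hydroxy-2-[(S)-hydroxy(4-hydroxy-3-methoxyphenyl)methyl]butanoic acid | COc1cc([C@@H](O)[C@@H](C(=O)O)[C@H](CO)Cc2ccc(OC)c(OC)c2)ccc1O | intermediate
16 | (3S,4R)-4-(3,4-dimethoxybenzyl)-3-[(S)-hydroxy(4-hydroxy-3-methoxyphenyl)methyl]oxolan-2-one | COc1cc([C@@H](O)[C@H]2C(=O)OC[C@@H]2Cc2ccc(OC)c(OC)c2)ccc1O | target

**Step count**
Total steps: 6. Longest linear sequence: 5 (step 1 or step 2, then steps 3 to 6).

**Steps most likely to fail**

Step 3. The two enolates are electronically alike, so the cross product is only statistically favoured. It must also be separated from two homodimers, and the aryl pivalate has to survive LiN(iPr)2. The fallback sets out from 7 and comes back at 12. Enolate 9 alone is coupled (LiN(iPr)2, then CuCl2), which needs no cross-selectivity. This gives the C2-symmetric (2R,3R)-2,3-bis(3-methoxy-4-pivaloyloxybenzyl)-1,4-bis[(4S)-4-isopropyl-2-oxo-1,3-oxazolidin-3-yl]butane-1,4-dione F1. LiOH/H2O2 takes it through (2R,3R)-2,3-bis(4-hydroxy-3-methoxybenzyl)butanediperoxoic acid F2, reduced by Na2SO3, to (2R,3R)-2,3-bis(4-hydroxy-3-methoxybenzyl)butanedioic acid F3. Its two phenols are homotopic, so one equivalent of Me2SO4 in aqueous NaOH can give only one monomethyl ether, which is 12. Recovered diphenol is recycled.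

Step 5. Species 13 or its protonated form has four escape routes:
- arylation by the veratryl ring to an aryltetralin
- loss of C9 as CO2 with re-aromatisation if the C9 acid is ionised
- tautomerisation to the arylidene succinic acid
- a second oxidation

The fallback sets out from 12 and comes back at 14, and it separates capture from ring closure. DDQ in methanol lets the solvent, present in huge excess, trap 13 first. This gives (2R,3S)-2-(3,4-dimethoxybenzyl)-3-[(4-hydroxy-3-methoxyphenyl)(methoxy)methyl]butanedioic acid F4 as both C7 epimers. Heating that ether in toluene over 4 Å sieves, with no added acid or base, re-forms the neutral quinone methide reversibly. The sieves remove methanol, and both epimers drain into the most stable closed form, the trans-aryl lactone 14.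

Step 6. If the lithium phenoxide expels the ring A carboxylate before hydride arrives, the quinone methide is reduced at C7 and 12 is regenerated. That material can be removed with bicarbonate and recycled. Partial reduction of the C9 carboxyl is the second risk. The fallback sets out from 14 and comes back at 15. It leaves ate-complex hydrides and crosses the redox gap in two stages through an isolated lactol. The electrophilic alane iBu2AlH (4 equiv, CH2Cl2, −78 °C) ties phenol and acid up as aluminium salts and stops at (2S,3S,4R)-4-(3,4-dimethoxybenzyl)-5-hydroxy-2-(4-hydroxy-3-methoxyphenyl)oxolane-3-carboxylic acid F5. In this lactol the group on C7 is no longer a carboxylate leaving group. NaBH4 in buffered MeOH at 0 °C can therefore reduce its open hydroxy aldehyde form safely to 15, which lactonises to 16 with AcOH as in step 6.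

**Further compounds**
F1 | step 3 | (2R,3R)-2,3-bis(3-methoxy-4-pivaloyloxybenzyl)-1,4-bis[(4S)-4-isopropyl-2-oxo-1,3-oxazolidin-3-yl]butane-1,4-dione | O=C(N1[C@@H](C(C)C)COC1=O)[C@H](Cc1ccc(OC(=O)C(C)(C)C)c(OC)c1)[C@@H](Cc1ccc(OC(=O)C(C)(C)C)c(OC)c1)C(=O)N1[C@@H](C(C)C)COC1=O
F2 | step 3 | (2R,3R)-2,3-bis(4-hydroxy-3-methoxybenzyl)butanediperoxoic acid | OOC(=O)[C@H](Cc1ccc(O)c(OC)c1)[C@@H](Cc1ccc(O)c(OC)c1)C(=O)OO
F3 | step 3 | (2R,3R)-2,3-bis(4-hydroxy-3-methoxybenzyl)butanedioic acid | OC(=O)[C@H](Cc1ccc(O)c(OC)c1)[C@@H](Cc1ccc(O)c(OC)c1)C(=O)O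
F4 | step 5 | (2R,3S)-2-(3,4-dimethoxybenzyl)-3-[(4-hydroxy-3-methoxyphenyl)(methoxy)methyl]butanedioic acid (C7 epimer mixture) | OC(=O)[C@H](Cc1ccc(OC)c(OC)c1)[C@@H](C(OC)c1ccc(O)c(OC)c1)C(=O)O
F5 | step 6 | (2S,3S,4R)-4-(3,4-dimethoxybenzyl)-5-hydroxy-2-(4-hydroxy-3-methoxyphenyl)oxolane-3-carboxylic acid (anomer mixture) | COc1cc([C@H]2OC(O)[C@H](Cc3ccc(OC)c(OC)c3)[C@@H]2C(=O)O)ccc1O
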